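The five-membered ring C1–C2–C3–C3a–C8a with its exocyclic C4 (hydroazulene numbering) is bought as thujone, whose cyclopropane bond C3–C4 lies exactly where the C3 hydroxyl must stand, cis to C4. The route rests on exchanging that C–C bond for two C–O bonds. The C2 bromide of C8a-allylated thujone opens to a C2=C3 enone in a radical chain, takes up one O2 at C4 and closes by peroxide conjugate addition to a cis-fused 1,2-dioxolane. O–O reduction, oxidation at C4, chelation-controlled methallylation and ring-closing metathesis between C6 and C7 then build the seven-membered ring; aroylation, directed reduction, acetylation and desilylation finish.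

Key step: step 3

Remark: hydroazulene locants of the target are used for every intermediate; β is the face of the five-membered ring that carries H-3a, α the face that carries C4. The C2 configuration of the bromoketone is immaterial and the β-bromide is drawn.

Step 1
Reactants: 1 (−)-α-thujone; 2 allyl bromide
Product: 4 C8a-allylated thujone (4-allylthujone), via potassium enolate 3 (not isolated)
Conditions: KH (0.95 equiv), THF, 0 °C to rt; then allyl bromide, −20 °C to rt
Reagents that add atoms: none
Why: Enolate C-alkylation: with a slight excess of ketone the enolates should equilibrate to the more substituted one (3), which erases the C8a centre of either thujone epimer, and allyl bromide should then attack C8a on the β face, away from the cyclopropane CH2, so that allyl and C4 end up trans.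

Step 2
Reactants: 4 C8a-allylated thujone
Product: 6 C2 bromoketone, via silyl enol ether 5 (not isolated)
Conditions: TMSOTf, Et3N, CH2Cl2, 0 °C; then NBS, −78 to 0 °C
Reagents that add atoms: N-bromosuccinimide, O=C1CCC(=O)N1Br (TMSOTf, C[Si](C)(C)OS(=O)(=O)C(F)(F)F, puts its silyl group only into intermediate 5)
Why: α-Bromination through a silyl enol ether: quaternary C8a leaves C2 as the only enolisable position, and NBS should brominate the enol ether there under non-acidic conditions that spare the cyclopropane and the allyl group.

Step 3
Reactants: 6 C2 bromoketone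
Product: 8 cis-fused 1,2-dioxolane ketone, via hydroperoxy enone 7 (not isolated)
Conditions: Bu3SnH (1.3 equiv, syringe pump), air/N2 (about 5% O2, slow stream), toluene (0.02 M), 0 °C; then CF3CH2OH, Et3N (0.3 equiv), 0 °C to rt
Reagents that add atoms: dioxygen, O=O
Why: Proposed new method: Bu3Sn radicals abstract bromine from 6 to give the C2 α-keto radical, a cyclopropylcarbinyl radical that opens the external C3–C4 bond to the C2=C3 enone and a primary C4 radical; O2 traps that radical and the peroxyl radical takes hydrogen from Bu3SnH, which gives hydroperoxide 7 and returns the stannyl radical to the chain. Et3N then triggers a polar 5-exo-trig conjugate addition of the hydroperoxide to C3, which closes the only new ring, the 1,2-dioxolane C3–O–O–C4–C3a. Closest known reaction types: external-bond opening of thujone-type bicyclo[3.1.0]hex-2-yl radicals, the aerobic tin hydride conversion of alkyl halides into hydroperoxides and alcohols, radical/O2 routes from vinylcyclopropanes to 1,2-dioxolanes, and amine-mediated hydroperoxide addition to enones. The one new stereocentre, C3, is fixed by the single-carbon tether from C3a, which permits only a cis ring fusion and so puts oxygen on the α face that C4 vacated (net retention), while C3a and C8a are not touched. The step needs cleavage of the exocyclic rather than the ring-fusion cyclopropane bond and O2 capture at C4 rather than C2; the first follows from the better overlap of the exocyclic bond with the radical orbital, the second from the low O2 concentration and from a stannyl rather than an alkyl chain carrier, which takes bromine from 6 far faster than the C4 radical can. Quaternary C8a leaves C2 as the only site that could have been brominated, a tertiary amine avoids dienamine formation that would scramble C3a, and the trans allyl group cannot trap the C4 radical because a 5-exo closure would give a trans-fused diquinane.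

Step 4
Reactants: 8 cis-fused 1,2-dioxolane ketone
Product: 9 keto diol
Conditions: Zn, AcOH, THF, 0 °C to rt
Reagents that add atoms: none
Why: Reductive cleavage of a dialkyl peroxide: zinc in acetic acid should break only the O–O bond, so both oxygens stay where the dioxolane placed them and the ketone, the alkene and all stereocentres are untouched.

Step 5
Reactants: 9 keto diol
Product: 10 β-hydroxy aldehyde
Conditions: TEMPO (10 mol %), PhI(OAc)2, CH2Cl2, rt; used crude
Reagents that add atoms: none
Why: Oxoammonium (TEMPO) oxidation is selective for the primary alcohol, cannot oxidise the tertiary C3 hydroxyl and stops at the aldehyde under near-neutral conditions that should limit epimerisation at C3a and retro-aldol cleavage.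

Step 6
Reactants: 10 β-hydroxy aldehyde; 11 methallyl bromide
Product: 12 diene keto diol
Conditions: In, THF/H2O (1:1), rt
Reagents that add atoms: none
Why: Indium Barbier allylation under Cram-chelate control: the reagent should add to the aldehyde and not to the hindered C1 ketone, and indium bridging the C3 hydroxyl and the aldehyde oxygen exposes the carbonyl face on the side of H-3a, away from quaternary C8a, which sets C4 as S.

Step 7
Reactants: 12 diene keto diol
Product: 13 trans-fused hydroazulenone diol
Conditions: second-generation Grubbs catalyst (H2IMes)(PCy3)Cl2Ru=CHPh (5 mol %), CH2Cl2 (0.005 M), 40 °C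
Reagents that add atoms: none
Why: Ring-closing metathesis between the allyl and methallyl alkenes should close the seven-membered ring (C3a, C4, C5, C6, C7, C8, C8a) as the trisubstituted C6=C7 alkene with loss of ethylene; the fusion can only be trans because C4 and C8 already sit on opposite faces.

Step 8
Reactants: 14 4-hydroxybenzoic acid
Product: 16 4-(tert-butyldimethylsilyloxy)benzoic acid, via bis-silyl derivative 15 (not isolated)
Conditions: TBSCl (2.3 equiv), imidazole, DMF, rt; then AcOH/THF/H2O, rt
Reagents that add atoms: tert-butyldimethylsilyl chloride, CC(C)(C)[Si](C)(C)Cl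
Why: Protecting-group installation: both acidic sites are silylated and mild aqueous acid then hydrolyses only the far more labile silyl ester, leaving the aryl silyl ether.

Step 9
Reactants: 13 trans-fused hydroazulenone diol; 16 4-(tert-butyldimethylsilyloxy)benzoic acid
Product: 17 C4 aroyl ester ketone
Conditions: DCC, DMAP (0.2 equiv), CH2Cl2, 0 °C to rt
Reagents that add atoms: none
Why: Steglich esterification should acylate the only secondary hydroxyl (C4) with retention, since its C–O bond is not broken, while the tertiary C3 hydroxyl is inert to the acylpyridinium species.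

Step 10
Reactants: 17 C4 aroyl ester ketone
Product: 18 C1 alcohol
Conditions: Me4NBH(OAc)3, MeCN/AcOH (1:1), −20 to 0 °C
Reagents that add atoms: none
Why: Saksena–Evans directed reduction: the C3 hydroxyl should exchange onto boron and deliver hydride to the α face of the C1 carbonyl, giving the trans-1,3-diol with the new hydroxyl β (1S), while the ester, the alkene and the aryl silyl ether are inert to this weak hydride.

Step 11
Reactants: 18 C1 alcohol
Product: 19 C1 acetate
Conditions: Ac2O, DMAP (cat.), pyridine, CH2Cl2, 0 °C to rt
Reagents that add atoms: acetic anhydride, CC(=O)OC(C)=O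
Why: DMAP-catalysed acylation should acetylate the secondary C1 hydroxyl and leave the tertiary C3 hydroxyl free.

Step 12
Reactants: 19 C1 acetate
Product: 20 target CNP0275279.1
Conditions: Bu4NF, AcOH (1:1), THF, 0 °C
Reagents that add atoms: none
Why: Fluoride desilylation should cleave the aryl silyl ether quickly at 0 °C, with acetic acid buffering the phenoxide so that neither the acetate nor the benzoate is transesterified.

Compound list

1 | (−)-α-thujone, (1S,4R,5R)-1-isopropyl-4-methylbicyclo[3.1.0]hexan-3-one (the commercial α/β mixture serves equally) | C[C@H]1C(=O)C[C@]2(C(C)C)C[C@H]12 | starting material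
2 | allyl bromide | C=CCBr | starting material
3 | potassium enolate of thujone (C1=C8a enolate; C3 and C3a as in 1) | CC1=C([O-])C[C@]2(C(C)C)C[C@H]12.[K+] | intermediate
4 | C8a-allylated thujone: 4-allyl-1-isopropyl-4-methylbicyclo[3.1.0]hexan-3-one, allyl β (anti to the cyclopropane CH2), methyl α | C=CC[C@@]1(C)C(=O)C[C@]2(C(C)C)C[C@H]12 | intermediate
5 | trimethylsilyl enol ether of 4 (C1=C2) | C=CC[C@@]1(C)C(O[Si](C)(C)C)=C[C@]2(C(C)C)C[C@H]12 | intermediate
6 | C2 bromoketone: 2-bromo derivative of 4, bromine drawn β (either epimer serves) | C=CC[C@@]1(C)C(=O)[C@@H](Br)[C@]2(C(C)C)C[C@H]12 | intermediate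
7 | hydroperoxy enone: 5-allyl-4-(hydroperoxymethyl)-3-isopropyl-5-methylcyclopent-2-enone, CH2OOH α, allyl β | C=CC[C@@]1(C)C(=O)C=C(C(C)C)[C@@H]1COO | intermediate
8 | cis-fused 1,2-dioxolane ketone: dioxolane C3–O–O–C4–C3a on the α face of the cyclopentanone, isopropyl β at C3, allyl β and methyl α at C8a | C=CC[C@@]1(C)C(=O)C[C@]2(C(C)C)OOC[C@H]12 | intermediate
9 | keto diol: cyclopentanone with tertiary 3α-OH, 3β-isopropyl, α-CH2OH at C3a, β-allyl and α-methyl at C8a | C=CC[C@@]1(C)C(=O)C[C@@](O)(C(C)C)[C@@H]1CO | intermediate
10 | β-hydroxy aldehyde: as 9 with CHO in place of CH2OH | C=CC[C@@]1(C)C(=O)C[C@@](O)(C(C)C)[C@@H]1C=O | intermediate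
11 | methallyl bromide (3-bromo-2-methylprop-1-ene) | C=C(C)CBr | starting material
12 | diene keto diol: as 9 with an (S)-1-hydroxy-3-methylbut-3-enyl group at C3a (C4 carbinol S) | C=CC[C@@]1(C)C(=O)C[C@@](O)(C(C)C)[C@@H]1[C@@H](O)CC(C)=C | intermediate
13 | trans-fused hydroazulenone diol, (3R,3aS,4S,8aR)-3,4-dihydroxy-3-isopropyl-6,8a-dimethyl-3,3a,4,5,8,8a-hexahydroazulen-1(2H)-one | O=C1C[C@@](O)(C(C)C)[C@@H]2[C@@H](O)CC(C)=CC[C@@]12C | intermediate
14 | 4-hydroxybenzoic acid | OC(=O)c1ccc(O)cc1 | starting material
15 | tert-butyldimethylsilyl 4-(tert-butyldimethylsilyloxy)benzoate | CC(C)(C)[Si](C)(C)OC(=O)c1ccc(O[Si](C)(C)C(C)(C)C)cc1 | intermediate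
16 | 4-(tert-butyldimethylsilyloxy)benzoic acid | OC(=O)c1ccc(O[Si](C)(C)C(C)(C)C)cc1 | intermediate
17 | C4 aroyl ester ketone, (3R,3aS,4S,8aR)-3-hydroxy-3-isopropyl-6,8a-dimethyl-1-oxo-1,2,3,3a,4,5,8,8a-octahydroazulen-4-yl 4-(tert-butyldimethylsilyloxy)benzoate | O=C1C[C@@](O)(C(C)C)[C@@H]2[C@@H](OC(=O)c3ccc(O[Si](C)(C)C(C)(C)C)cc3)CC(C)=CC[C@@]12C | intermediate
18 | C1 alcohol, the (1S)-1β-hydroxy compound from 17 (1,3-trans diol) | O[C@H]1C[C@@](O)(C(C)C)[C@@H]2[C@@H](OC(=O)c3ccc(O[Si](C)(C)C(C)(C)C)cc3)CC(C)=CC[C@@]12C | intermediate
19 | C1 acetate of 18 | CC(=O)O[C@H]1C[C@@](O)(C(C)C)[C@@H]2[C@@H](OC(=O)c3ccc(O[Si](C)(C)C(C)(C)C)cc3)CC(C)=CC[C@@]12C | intermediate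
20 | CNP0275279.1, (1S,3R,3aS,4S,8aR)-1-acetoxy-3-hydroxy-3-isopropyl-6,8a-dimethyl-1,2,3,3a,4,5,8,8a-octahydroazulen-4-yl 4-hydroxybenzoate | CC(=O)O[C@H]1C[C@@](O)(C(C)C)[C@@H]2[C@@H](OC(=O)c3ccc(O)cc3)CC(C)=CC[C@@]12C | target

Total step count: 12. Longest linear sequence: 11 steps (steps 1–7 and 9–12, from thujone).

Steps most likely to fail

Step 3 (proposed new method). The hydroperoxide may be reduced by the stannane before it cyclises, or peroxide addition to the fully substituted C3 may stay incomplete or be followed by base-induced O–O fragmentation. Fallback with known reaction types: from bromoketone 6 the same radical opening is run with excess Bu3SnH under air and finished with PPh3 (aerobic tin hydride hydroxylation of halides), which deliberately takes hydroperoxide 7 down to the hydroxymethyl enone F1. PhB(OH)2 with a catalytic tertiary amine should then form the boronic hemiester at the C4 hydroxyl and add its B–OH to C3 (intramolecular boronate oxa-Michael addition), giving the cis-fused cyclic phenylboronate F2. H2O2/NaHCO3 cleaves the boronate to keto diol 9, where the route resumes without passing through dioxolane 8.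

Step 6. Facial selectivity may be poor if the hindered tertiary C3 hydroxyl does not hold indium in a chelate in the aqueous medium. Fallback: from aldehyde 10 the addition is accepted with whatever selectivity it shows, and the C4-epimeric diene keto diol F3 is cyclised with the same ruthenium carbene to the C4-epimeric hydroazulenone diol F4. A Mitsunobu esterification with acid 16 (PPh3, DIAD, toluene) should then install the aroyl ester with inversion at C4 and rejoin the route at ester 17.

Step 10. Hydride transfer from boron bound to the hindered tertiary hydroxyl may be too slow, so that the ketone is not reduced or is reduced by external attack on the β face. Fallback: from ketone 17, NaBH4 in MeOH at −20 °C should attack from the β face, anti to the α methyl on C8a, and give the C1-epimeric alcohol F5. A Mitsunobu reaction with acetic acid (PPh3, DIAD) should then invert C1 and install the acetate in one operation, rejoining the route at acetate 19.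

Further compounds

F1 | step 3 | hydroxymethyl enone, 5-allyl-4-(hydroxymethyl)-3-isopropyl-5-methylcyclopent-2-enone (CH2OH α, allyl β) | C=CC[C@@]1(C)C(=O)C=C(C(C)C)[C@@H]1CO
F2 | step 3 | cyclic phenylboronate of keto diol 9 (1,3,2-dioxaborinane across C3–O and C4–O, cis-fused) | C=CC[C@@]1(C)C(=O)C[C@]2(C(C)C)OB(c3ccccc3)OC[C@H]12
F3 | step 6 | C4-epimeric diene keto diol (C4 carbinol R) | C=CC[C@@]1(C)C(=O)C[C@@](O)(C(C)C)[C@@H]1[C@H](O)CC(C)=C
F4 | step 6 | C4-epimeric hydroazulenone diol | O=C1C[C@@](O)(C(C)C)[C@@H]2[C@H](O)CC(C)=CC[C@@]12C
F5 | step 10 | C1-epimeric alcohol (1α-hydroxy, cis-1,3-diol) | O[C@@H]1C[C@@](O)(C(C)C)[C@@H]2[C@@H](OC(=O)c3ccc(O[Si](C)(C)C(C)(C)C)cc3)CC(C)=CC[C@@]12C
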